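## Retrosynthetic overview
1. The chalcone C=C is made last by Claisen–Schmidt condensation after global desilylation. The E-alkene of the side chain comes from cross-metathesis of a terminal vinyl group with an (S)-homoallylic silyl ether.
2. The tetrahydropyran (THP) is formed once, by stereoconvergent, thermodynamically controlled intramolecular SN1 etherification of a 1,5-diol carrying a p-silyloxybenzylic carbinol. This gives the all-equatorial, 2,6-cis ring.
3. The bold core (Steps 7 and 9): an organocatalytic iminium Friedel–Crafts of the chalcone A-ring acetophenone onto an (E)-enal sets C4. A Carreira-type synergistic Ir/enamine α-allylation then sets C5 and the benzylic/allylic centre, which I call Cε.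
4. One (S)-homoallylic alcohol from Keck allylation supplies both C2 (via its enal) and the C-f carbinol side chain.

Assumptions:
- 2',4'-Dihydroxy-6'-methoxyacetophenone is commercially available.
- The Friedel–Crafts step attacks C3' (between the 2'-OH and 4'-OR), the most activated and least hindered site.
- The enantiomer of each chiral catalyst is chosen to give the stated configurations.

Numbering used below: THP C2 carries CH2CH2Ar, C4 carries the A-ring aryl, C5 carries the side chain, C6 carries Ar. Cε is the side-chain benzylic carbon, and C-f is the side-chain carbinol.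

## Route

**Step 1**
Reactants: 1 methyl 3-(4-hydroxyphenyl)propanoate
Product: 2 methyl 3-(4-TBSO-phenyl)propanoate
Conditions: TBSCl, imidazole, DMF, 0 °C → rt
Reagents that add atoms: TBSCl, `C[Si](C)(C(C)(C)C)Cl`
Why: Silylation of the phenol gives a group that survives Grignard, metathesis and mild acid; it is removed only at the end by fluoride.

**Step 2**
Reactants: 2
Product: 3 3-(4-TBSO-phenyl)propanal
Conditions: DIBAL-H (1.1 equiv), CH2Cl2, −78 °C
Reagents that add atoms: none
Why: Partial ester reduction at low temperature stops at the aldehyde, which is the electrophile for the asymmetric allylation.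

**Step 3**
Reactants: 3; 4 allyltributylstannane
Product: 5 (S)-1-(4-TBSO-phenyl)hex-5-en-3-ol
Conditions: 4, (R)-BINOL (20 mol%), Ti(OiPr)4 (10 mol%), 4 Å MS, CH2Cl2, −20 °C
Reagents that add atoms: allyltributylstannane, `C=CC[Sn](CCCC)(CCCC)CCCC` (the allyl group)
Why: Keck catalytic asymmetric allylation; the chiral Ti–BINOL Lewis acid selects the aldehyde face and sets the (S)-carbinol that becomes both C2 and C-f.

**Step 4**
Reactants: 5
Product: 6 (S)-TES ether of 5
Conditions: TESCl, imidazole, DMF, 0 °C
Reagents that add atoms: TESCl, `CC[Si](CC)(CC)Cl`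
Why: A triethylsilyl group is acid-labile enough to be removed in the presence of the aryl TBS ethers later, and it is inert to metathesis and Grignard conditions; the stereocentre is untouched.

**Step 5**
Reactants: 6; 7 acrolein
Product: 8 (S,E)-5-(TESO)-7-(4-TBSO-phenyl)hept-2-enal
Conditions: 7 (10 equiv), Hoveyda–Grubbs II (5 mol%), CH2Cl2, 40 °C
Reagents that add atoms: none
Why: Olefin cross-metathesis of a type I terminal alkene with acrolein gives the thermodynamic (E)-enal, which carries C6 (CHO), C5, C4, C3 and C2.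

**Step 6**
Reactants: 9 2',4'-dihydroxy-6'-methoxyacetophenone
Product: 10 2'-hydroxy-4'-TBSO-6'-methoxyacetophenone
Conditions: TBSCl (1.05 equiv), imidazole, DMF, 0 °C
Reagents that add atoms: TBSCl, `C[Si](C)(C(C)(C)C)Cl`
Why: Only the 4'-OH is silylated, because the 2'-OH is locked in a hydrogen bond to the acetyl C=O; the free 2'-OH is kept for later chelation control.

**Step 7**
Reactants: 8; 10
Product: 11 (R)-3-aryl-aldehyde, OHC–CH2–C4H(Ar')–CH2–C2H(OTES)–CH2CH2Ar
Conditions: (S)-diphenylprolinol TMS ether (20 mol%), 2-nitrobenzoic acid (20 mol%), CH2Cl2, 0 °C → rt, 48 h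
Reagents that add atoms: none
Why: Proposed new method: Jørgensen–Hayashi iminium-ion Friedel–Crafts alkylation in which the very electron-rich C3' of 10 (ortho,ortho,para-oxygenated) adds to the (E)-iminium of 8 to set C4 as R, with the remote C2 centre exerting negligible induction; the closest known reaction is organocatalytic Friedel–Crafts of phloroglucinols and naphthols with enals.

**Step 8**
Reactants: 12 4-TBSO-benzaldehyde
Product: 13 (±)-1-(4-TBSO-phenyl)prop-2-en-1-ol
Conditions: vinylMgBr, THF, 0 °C, 1 h
Reagents that add atoms: vinylmagnesium bromide, `C=C[Mg]Br`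
Why: Simple 1,2-addition to the aldehyde; the racemic branched allylic alcohol is an acceptable substrate because the Ir π-allyl erases its stereochemistry.

**Step 9**
Reactants: 11; 13
Product: 14 aldehyde with C4 (R), C5 (R) and Cε (S)
Conditions: [Ir(cod)Cl]2 (2 mol%), Carreira phosphoramidite ligand (8 mol%), diarylprolinol TMS ether (20 mol%), acid co-catalyst, dioxane, 25–40 °C
Reagents that add atoms: none (13 supplies the CH(Ar)CH=CH2 unit with loss of water)
Why: Proposed new method: synergistic Ir/enamine α-allylation extended to a β-aryl, β-branched aldehyde. The enamine face is set by the amine and the π-allyl-Ir face by the ligand, giving branched, anti-Markovnikov-free C–C bond formation to the benzylic carbon with the terminal vinyl retained; the catalyst pair is picked from the four-way stereodivergent matrix, and the closest known reaction is Carreira's Ir/amine α-allylation of aldehydes.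

**Step 10**
Reactants: 14; 15 (4-bromophenoxy)-TBS, used as its Grignard reagent
Product: 16 diastereomeric benzylic alcohol (C6 epimers, ~1:1)
Conditions: 15, Mg, THF, reflux, then add 14 (2.5 equiv ArMgBr), THF, −78 → 0 °C
Reagents that add atoms: 4-(TBSO)C6H4MgBr from 15 and Mg, `C[Si](C)(C(C)(C)C)Oc1ccc([Mg]Br)cc1`
Why: Grignard 1,2-addition is selective for the aldehyde because the acetophenone is tied up as its unreactive magnesium phenoxide chelate; the C6 configuration is irrelevant because it is equilibrated in Step 12.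

**Step 11**
Reactants: 16
Product: 17 diol, free C2–OH and C6–OH
Conditions: AcOH/THF/H2O (3:1:1), 25 °C
Reagents that add atoms: none
Why: Mild acid hydrolysis cleaves the secondary TES ether selectively, leaving the aryl TBS ethers intact.

**Step 12**
Reactants: 17
Product: 18 THP with a terminal vinyl group at Cε
Conditions: Bi(OTf)3 (5 mol%), CH2Cl2, 0 °C → rt
Reagents that add atoms: none
Why: Proposed new method: Lewis-acid ionisation of the p-silyloxybenzylic C6–OH gives a stabilised cation that is captured intramolecularly by C2–OH; because ionisation is reversible, the system funnels to the all-equatorial chair (2,6-cis, 4,5-trans) dictated by the fixed C2 (S), C4 (R) and C5 (R) centres, and the closest known reaction is dehydrative cyclisation of benzylic 1,5-diols to cis-2,6-THPs.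

**Step 13**
Reactants: 18; 6 (4 equiv)
Product: 19 fully silylated acetophenone with the (E)-side chain
Conditions: Grubbs II (10 mol%), CH2Cl2, 40 °C, 16 h
Reagents that add atoms: none
Why: Cross-metathesis of the α-branched terminal vinyl with a type I homoallylic silyl ether gives the E-alkene and installs the (S)-C-f carbinol.

**Step 14**
Reactants: 19
Product: 20 deprotected acetophenone (six silyl groups removed)
Conditions: TBAF (12 equiv), AcOH (12 equiv), THF, 0 °C → rt
Reagents that add atoms: none
Why: Buffered fluoride removes all aryl and alkyl silyl ethers in one operation without touching the benzylic THP ether or the alkene.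

**Step 15**
Reactants: 20; 21 4-hydroxybenzaldehyde
Product: 22 target
Conditions: 21 (3 equiv), 50% aq KOH, EtOH, 25 °C, 72 h, N2; then 1 M HCl to pH 3
Reagents that add atoms: none
Why: Claisen–Schmidt aldol condensation gives the (E)-chalcone, with no stereocentre involved; this mirrors the direct isoliquiritigenin-type synthesis from a free-phenol acetophenone and 4-hydroxybenzaldehyde.

## Compound list
1 | methyl 3-(4-hydroxyphenyl)propanoate | `COC(=O)CCc1ccc(O)cc1` | starting material
2 | methyl 3-(4-TBSO-phenyl)propanoate | `COC(=O)CCc1ccc(O[Si](C)(C)C(C)(C)C)cc1` | intermediate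
3 | 3-(4-TBSO-phenyl)propanal | `O=CCCc1ccc(O[Si](C)(C)C(C)(C)C)cc1` | intermediate
4 | allyltributylstannane | `C=CC[Sn](CCCC)(CCCC)CCCC` | starting material
5 | (S)-1-(4-TBSO-phenyl)hex-5-en-3-ol | `C=CC[C@@H](O)CCc1ccc(O[Si](C)(C)C(C)(C)C)cc1` | intermediate
6 | (S)-TES ether of 5 | `C=CC[C@@H](O[Si](CC)(CC)CC)CCc1ccc(O[Si](C)(C)C(C)(C)C)cc1` | intermediate
7 | acrolein | `C=CC=O` | starting material
8 | (S,E)-5-(TESO)-7-(4-TBSO-phenyl)hept-2-enal | `O=C/C=C/C[C@@H](O[Si](CC)(CC)CC)CCc1ccc(O[Si](C)(C)C(C)(C)C)cc1` | intermediate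
9 | 2',4'-dihydroxy-6'-methoxyacetophenone | `COc1cc(O)cc(O)c1C(C)=O` | starting material
10 | 2'-hydroxy-4'-TBSO-6'-methoxyacetophenone | `COc1cc(O[Si](C)(C)C(C)(C)C)cc(O)c1C(C)=O` | intermediate
11 | Friedel–Crafts adduct aldehyde (C4 R, C2 S) | `O=CC[C@H](c1c(O)c(C(C)=O)c(OC)cc1O[Si](C)(C)C(C)(C)C)C[C@@H](O[Si](CC)(CC)CC)CCc1ccc(O[Si](C)(C)C(C)(C)C)cc1` | intermediate
12 | 4-TBSO-benzaldehyde | `O=Cc1ccc(O[Si](C)(C)C(C)(C)C)cc1` | starting material
13 | (±)-1-(4-TBSO-phenyl)prop-2-en-1-ol | `C=CC(O)c1ccc(O[Si](C)(C)C(C)(C)C)cc1` | intermediate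
14 | allylation product aldehyde (C4 R, C5 R, Cε S) | `O=C[C@@H]([C@H](C=C)c1ccc(O[Si](C)(C)C(C)(C)C)cc1)[C@H](c1c(O)c(C(C)=O)c(OC)cc1O[Si](C)(C)C(C)(C)C)C[C@@H](O[Si](CC)(CC)CC)CCc1ccc(O[Si](C)(C)C(C)(C)C)cc1` | intermediate
15 | (4-bromophenoxy)-TBS | `CC(C)(C)[Si](C)(C)Oc1ccc(Br)cc1` | starting material
16 | benzylic alcohol (C6 epimeric mixture) | `OC(c1ccc(O[Si](C)(C)C(C)(C)C)cc1)[C@@H]([C@H](C=C)c1ccc(O[Si](C)(C)C(C)(C)C)cc1)[C@H](c1c(O)c(C(C)=O)c(OC)cc1O[Si](C)(C)C(C)(C)C)C[C@@H](O[Si](CC)(CC)CC)CCc1ccc(O[Si](C)(C)C(C)(C)C)cc1` | intermediate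
17 | 1,5-diol | `OC(c1ccc(O[Si](C)(C)C(C)(C)C)cc1)[C@@H]([C@H](C=C)c1ccc(O[Si](C)(C)C(C)(C)C)cc1)[C@H](c1c(O)c(C(C)=O)c(OC)cc1O[Si](C)(C)C(C)(C)C)C[C@@H](O)CCc1ccc(O[Si](C)(C)C(C)(C)C)cc1` | intermediate
18 | THP with terminal vinyl | `COc1cc(O[Si](C)(C)C(C)(C)C)c([C@@H]2C[C@H](CCc3ccc(O[Si](C)(C)C(C)(C)C)cc3)O[C@H](c3ccc(O[Si](C)(C)C(C)(C)C)cc3)[C@H]2[C@H](C=C)c2ccc(O[Si](C)(C)C(C)(C)C)cc2)c(O)c1C(C)=O` | intermediate
19 | silylated acetophenone with side chain | `COc1cc(O[Si](C)(C)C(C)(C)C)c([C@@H]2C[C@H](CCc3ccc(O[Si](C)(C)C(C)(C)C)cc3)O[C@H](c3ccc(O[Si](C)(C)C(C)(C)C)cc3)[C@H]2[C@H](/C=C/C[C@@H](O[Si](CC)(CC)CC)CCc2ccc(O[Si](C)(C)C(C)(C)C)cc2)c2ccc(O[Si](C)(C)C(C)(C)C)cc2)c(O)c1C(C)=O` | intermediate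
20 | polyphenolic acetophenone | `COc1cc(O)c([C@@H]2C[C@H](CCc3ccc(O)cc3)O[C@H](c3ccc(O)cc3)[C@H]2[C@H](/C=C/C[C@@H](O)CCc2ccc(O)cc2)c2ccc(O)cc2)c(O)c1C(C)=O` | intermediate
21 | 4-hydroxybenzaldehyde | `O=Cc1ccc(O)cc1` | starting material
22 | target | `COc1cc(O)c([C@@H]2C[C@H](CCc3ccc(O)cc3)O[C@H](c3ccc(O)cc3)[C@H]2[C@H](/C=C/C[C@@H](O)CCc2ccc(O)cc2)c2ccc(O)cc2)c(O)c1C(=O)/C=C/c1ccc(O)cc1` | target

## Summary
Total step count: 15.
Longest linear sequence: 13 steps (1 → 2 → 3 → 5 → 6 → 8 → 11 → 14 → 16 → 17 → 18 → 19 → 20 → 22).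

Three steps most likely to fail:
1. **Step 9 (Ir/amine allylation of the hindered aldehyde 11).** Fallback: change the approach to an Ireland–Claisen rearrangement of a cinnamyl-type ester to set C5 and Cε, followed by lactonisation, ArLi addition and Et3SiH/BF3 reduction to the THP.
2. **Step 7 (Friedel–Crafts onto a β-alkyl enal with a di-ortho-substituted arene, with C3'/C5' regiochemistry in question).** Fallback: Rh-catalysed Hayashi–Miyaura 1,4-addition of a C5'-blocked aryl boronate to the corresponding (E)-enoate, then DIBAL reduction to the aldehyde.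
3. **Step 12 (stereoconvergent dehydrative cyclisation; risks are C5 epimerisation through styrene formation, chroman formation by the 2'-OH, and TBS loss).** Fallback: oxidise the C6 carbinol to the aryl ketone and close the ring by Et3SiH/TMSOTf reductive etherification, which delivers the 2,6-cis THP by axial hydride attack on the oxocarbenium ion.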